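The tetrahydrofuran ring (O1, C2–C5) is traced back to a C2-symmetric succinate: ring carbons C3/C4 (C8/C8') are the α-carbons, ring carbons C2/C5 (C9/C9') the ester carbons, and the two exocyclic benzylic carbinol carbons (C7/C7') the β-carbons of two cinnamate units. Each benzylic C–O bond therefore enters as a C–B bond. One copper-catalysed, ligand-controlled twofold conjugate borylation of dimethyl (2E,3E)-2,3-bis(4-benzyloxy-3-methoxybenzylidene)succinate, a twisted diene diester from two Stobbe condensations, places boron on C7/C7' and hydrogen on C8/C8' and sets both carbinol stereocentres; C8/C8' are then settled in a cis-fused bis-lactone.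

Key step: step 5

Remark on numbering: lignan numbering is used throughout (C7/C7' benzylic carbons, C8/C8' ring methines, C9/C9' ring methylenes); "aryl" means 4-benzyloxy-3-methoxyphenyl.

Assumption: the (R,S)-configured Josiphos ligand is taken to deliver boron to the alkene face that makes both benzylic carbons (S), as with simple (E)-cinnamates; if a test reaction shows the opposite sense, the enantiomeric ligand is used and nothing else changes.

Step 1
Reactants: 1 O-benzylvanillin (4-benzyloxy-3-methoxybenzaldehyde); 2 dimethyl succinate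
Product: 3 (E)-4-(4-benzyloxy-3-methoxyphenyl)-3-(methoxycarbonyl)but-3-enoic acid
Conditions: NaOMe, MeOH, reflux; then aq. HCl
Reagents that add atoms: none
Why: Stobbe condensation, in which the succinate enolate adds to the aldehyde, the alkoxide closes a paraconate lactone and E1cB ring opening gives the half-ester irreversibly as its carboxylate, with the aryl group trans to the conjugated ester (E) for steric reasons; the aryl benzyl ether is inert to methoxide.

Step 2
Reactants: 3 (E)-4-(4-benzyloxy-3-methoxyphenyl)-3-(methoxycarbonyl)but-3-enoic acid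
Product: 4 dimethyl (E)-2-(4-benzyloxy-3-methoxybenzylidene)succinate
Conditions: MeI, K2CO3, DMF, rt
Reagents that add atoms: iodomethane, CI
Why: SN2 O-alkylation of the carboxylate restores the diester needed for a second condensation under non-acidic conditions that leave the alkene geometry and the benzyl ether untouched.

Step 3
Reactants: 4 dimethyl (E)-2-(4-benzyloxy-3-methoxybenzylidene)succinate; 1 O-benzylvanillin
Product: 5 (2E,3E)-2,3-bis(4-benzyloxy-3-methoxybenzylidene)-4-methoxy-4-oxobutanoic acid
Conditions: NaOMe, MeOH, reflux; then aq. HCl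
Reagents that add atoms: none
Why: second Stobbe condensation at the remaining CH2 (α to the saturated ester), again through lactone formation and E1cB opening, which should give the (E,E)-half-ester because each aryl group avoids its neighbouring ester.

Step 4
Reactants: 5 (2E,3E)-2,3-bis(4-benzyloxy-3-methoxybenzylidene)-4-methoxy-4-oxobutanoic acid
Product: 6 dimethyl (2E,3E)-2,3-bis(4-benzyloxy-3-methoxybenzylidene)succinate
Conditions: MeI, K2CO3, DMF, rt
Reagents that add atoms: iodomethane, CI
Why: SN2 O-methylation of the carboxylate gives the symmetric diester in which both alkenes are equivalent cinnamate-type acceptors.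

Step 5
Reactants: 6 dimethyl (2E,3E)-2,3-bis(4-benzyloxy-3-methoxybenzylidene)succinate; 7 bis(pinacolato)diboron
Product: 8 dimethyl 2,3-bis[(S)-(4-benzyloxy-3-methoxyphenyl)(4,4,5,5-tetramethyl-1,3,2-dioxaborolan-2-yl)methyl]succinate (C8/C8' not yet defined)
Conditions: CuCl (10 mol %), NaOt-Bu (15 mol %), (R)-1-[(S)-2-(diphenylphosphino)ferrocenyl]ethyldicyclohexylphosphine [(R,S)-Josiphos, 11 mol %], B2pin2 (2.5 equiv), MeOH (5 equiv), THF, rt
Reagents that add atoms: bis(pinacolato)diboron (compound 7), CC1(C)OB(OC1(C)C)B1OC(C)(C)C(C)(C)O1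
Why: The ligated monovalent copper alkoxide reacts with B2pin2 to give L*Cu–Bpin, which adds syn across each C7=C8 bond with boron to the benzylic β-carbon and copper to the α-carbon (copper enolate); methanol protonates the enolate at C8 and returns L*Cu–OMe, which is borylated again. The closest known reaction type is the copper–bisphosphine-catalysed enantioselective β-borylation of (E)-cinnamates and α-substituted enoates; no ring is closed. The two new stereocentres C7 and C7' are set by the Josiphos ligand, which discriminates the enantiotopic alkene faces, and because both ends react under catalyst control a wrong-sense event ends mostly in the separable (S,R) diastereomer, so the C2-symmetric (S,S) product should be enriched in enantiopurity. Regioselectivity (boron to C7) follows from the polarisation of the cinnamate, and aryl benzyl ethers and methyl esters are inert to the copper boryl. Protonation at the α- and not the γ-carbon of the cross-conjugated enolate is secured by the twist of the 2,3-disubstituted diene, which keeps the remaining benzylidene out of conjugation, and by kinetic protonation at the enolate carbon. Protonation anti to the bulky, electron-releasing C–B bond is expected to favour the 7,8-syn arrangement needed later, but C8/C8' need not be controlled here.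

Step 6
Reactants: 8 dimethyl 2,3-bis[(S)-(4-benzyloxy-3-methoxyphenyl)(4,4,5,5-tetramethyl-1,3,2-dioxaborolan-2-yl)methyl]succinate
Product: 10 (3S,3aS,6S,6aS)-3,6-bis(4-benzyloxy-3-methoxyphenyl)tetrahydro-1H,3H-furo[3,4-c]furan-1,4-dione (exo,exo bis-lactone), via diol diester 9 (not isolated)
Conditions: NaBO3·4H2O, THF/H2O (1:1), rt; extractive work-up; then DBU (0.3 equiv), toluene, 4 Å MS, 80 °C
Reagents that add atoms: sodium perborate tetrahydrate, [Na+].[O-]OB=O.O.O.O.O
Why: perborate oxidation replaces each C–B bond by C–OH with retention (1,2-shift of carbon from boron to oxygen), and DBU then drives γ-lactonisation of each 7-OH onto the distal ester while the α-carbons epimerise by reversible enolisation, so the diastereomers should converge on the cis-fused 2,6-diaryl-3,7-dioxabicyclo[3.3.0]octane-4,8-dione with both aryl groups on the convex face (thermodynamic control that fixes C8/C8' relative to the ligand-set C7/C7'), ring-opening β-elimination of the lactone carboxylate being a stereoelectronically disfavoured 5-endo-type process that should be slower than proton return in the amidinium ion pair.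

Step 7
Reactants: 10 (3S,3aS,6S,6aS)-3,6-bis(4-benzyloxy-3-methoxyphenyl)tetrahydro-1H,3H-furo[3,4-c]furan-1,4-dione
Product: 12 (2S,3S)-2,3-bis[(S)-(4-benzyloxy-3-methoxyphenyl)(tert-butyldimethylsilyloxy)methyl]-N1,N4-dimethoxy-N1,N4-dimethylsuccinamide, via hydroxy amide 11 (not isolated)
Conditions: MeNHOMe·HCl, AlMe3, CH2Cl2, 0 °C to rt; Rochelle-salt work-up; then TBSOTf, 2,6-lutidine, CH2Cl2, −78 to 0 °C
Reagents that add atoms: N,O-dimethylhydroxylamine hydrochloride, CNOC.Cl; tert-butyldimethylsilyl triflate, CC(C)(C)[Si](C)(C)OS(=O)(=O)C(F)(F)F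
Why: aluminium amide-mediated aminolysis opens both lactones at the acyl C–O bond (no change at C7 or C8) to the bis(N-methoxy-N-methylamide), and immediate silylation of the freed benzylic hydroxyls with the silyl triflate blocks relactonisation and marks O7/O7' apart from the later primary hydroxyls.

Step 8
Reactants: 12 (2S,3S)-2,3-bis[(S)-(4-benzyloxy-3-methoxyphenyl)(tert-butyldimethylsilyloxy)methyl]-N1,N4-dimethoxy-N1,N4-dimethylsuccinamide
Product: 14 (2R,3R)-2,3-bis[(S)-(4-benzyloxy-3-methoxyphenyl)(tert-butyldimethylsilyloxy)methyl]butane-1,4-diol, via dialdehyde 13 (not isolated)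
Conditions: i-Bu2AlH, THF, −78 °C; then MeOH, NaBH4, −78 to 0 °C; aq. Rochelle salt
Reagents that add atoms: none
Why: the aluminium hydride adds once to each N-methoxy-N-methylamide and the chelated tetrahedral aluminate holds until the protic quench, when borohydride reduces the released α-branched aldehydes at low temperature before they can epimerise at C8/C8'.

Step 9
Reactants: 14 (2R,3R)-2,3-bis[(S)-(4-benzyloxy-3-methoxyphenyl)(tert-butyldimethylsilyloxy)methyl]butane-1,4-diol
Product: 15 (3R,4R)-3,4-bis[(S)-(4-benzyloxy-3-methoxyphenyl)(tert-butyldimethylsilyloxy)methyl]tetrahydrofuran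
Conditions: PPh3, DIAD, THF, 0 °C to rt
Reagents that add atoms: none
Why: Mitsunobu cyclodehydration, in which one primary hydroxyl is activated as its alkoxyphosphonium ion and displaced by the other in a 5-exo-tet SN2 closure under neutral conditions, so no alkoxide arises that could cause 1,3-silyl migration and no stereocentre lies at a reacting carbon.

Step 10
Reactants: 15 (3R,4R)-3,4-bis[(S)-(4-benzyloxy-3-methoxyphenyl)(tert-butyldimethylsilyloxy)methyl]tetrahydrofuran
Product: 16 (3R,4R)-3,4-bis[(S)-(4-benzyloxy-3-methoxyphenyl)(hydroxy)methyl]tetrahydrofuran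
Conditions: TBAF, THF, rt
Reagents that add atoms: none
Why: fluoride-driven Si–O cleavage frees the two benzylic hydroxyls, and with the phenols still benzylated no phenoxide is present that could expel a benzylic oxygen through a quinone methide.

Step 11
Reactants: 16 (3R,4R)-3,4-bis[(S)-(4-benzyloxy-3-methoxyphenyl)(hydroxy)methyl]tetrahydrofuran
Product: 17 (3R,4R)-3,4-bis[(S)-hydroxy(4-hydroxy-3-methoxyphenyl)methyl]tetrahydrofuran (target, 7S,8R,7'S,8'R)
Conditions: H2 (1 atm), 10% Pd/C, EtOAc, rt
Reagents that add atoms: none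
Why: heterogeneous hydrogenolysis cleaves the two aryl benzyl ethers much faster than the secondary benzylic C–OH bonds under neutral conditions at atmospheric pressure, and the reaction is stopped once debenzylation is complete.

Compound list

1 | O-benzylvanillin (4-benzyloxy-3-methoxybenzaldehyde) | COc1cc(C=O)ccc1OCc1ccccc1 | starting material
2 | dimethyl succinate | COC(=O)CCC(=O)OC | starting material
3 | (E)-4-(4-benzyloxy-3-methoxyphenyl)-3-(methoxycarbonyl)but-3-enoic acid | COC(=O)/C(=C/c1ccc(OCc2ccccc2)c(OC)c1)CC(=O)O | intermediate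
4 | dimethyl (E)-2-(4-benzyloxy-3-methoxybenzylidene)succinate | COC(=O)/C(=C/c1ccc(OCc2ccccc2)c(OC)c1)CC(=O)OC | intermediate
5 | (2E,3E)-2,3-bis(4-benzyloxy-3-methoxybenzylidene)-4-methoxy-4-oxobutanoic acid | COC(=O)/C(=C/c1ccc(OCc2ccccc2)c(OC)c1)C(=C/c1ccc(OCc2ccccc2)c(OC)c1)\C(=O)O | intermediate
6 | dimethyl (2E,3E)-2,3-bis(4-benzyloxy-3-methoxybenzylidene)succinate | COC(=O)/C(=C/c1ccc(OCc2ccccc2)c(OC)c1)C(=C/c1ccc(OCc2ccccc2)c(OC)c1)\C(=O)OC | intermediate
7 | bis(pinacolato)diboron | CC1(C)OB(OC1(C)C)B1OC(C)(C)C(C)(C)O1 | starting material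
8 | dimethyl 2,3-bis[(S)-(4-benzyloxy-3-methoxyphenyl)(4,4,5,5-tetramethyl-1,3,2-dioxaborolan-2-yl)methyl]succinate (C8/C8' undefined) | COC(=O)C([C@H](B1OC(C)(C)C(C)(C)O1)c1ccc(OCc2ccccc2)c(OC)c1)C([C@H](B1OC(C)(C)C(C)(C)O1)c1ccc(OCc2ccccc2)c(OC)c1)C(=O)OC | intermediate
9 | dimethyl 2,3-bis[(S)-(4-benzyloxy-3-methoxyphenyl)(hydroxy)methyl]succinate (C8/C8' undefined; not isolated) | COC(=O)C([C@H](O)c1ccc(OCc2ccccc2)c(OC)c1)C([C@H](O)c1ccc(OCc2ccccc2)c(OC)c1)C(=O)OC | intermediate
10 | (3S,3aS,6S,6aS)-3,6-bis(4-benzyloxy-3-methoxyphenyl)tetrahydro-1H,3H-furo[3,4-c]furan-1,4-dione (cis-fused, both aryl groups exo) | COc1cc([C@H]2OC(=O)[C@@H]3[C@@H](c4ccc(OCc5ccccc5)c(OC)c4)OC(=O)[C@H]23)ccc1OCc1ccccc1 | intermediate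
11 | (2S,3S)-2,3-bis[(S)-(4-benzyloxy-3-methoxyphenyl)(hydroxy)methyl]-N1,N4-dimethoxy-N1,N4-dimethylsuccinamide (not isolated) | COc1cc([C@@H](O)[C@@H](C(=O)N(C)OC)[C@H](C(=O)N(C)OC)[C@H](O)c2ccc(OCc3ccccc3)c(OC)c2)ccc1OCc1ccccc1 | intermediate
12 | (2S,3S)-2,3-bis[(S)-(4-benzyloxy-3-methoxyphenyl)(tert-butyldimethylsilyloxy)methyl]-N1,N4-dimethoxy-N1,N4-dimethylsuccinamide | COc1cc([C@@H](O[Si](C)(C)C(C)(C)C)[C@@H](C(=O)N(C)OC)[C@H](C(=O)N(C)OC)[C@H](O[Si](C)(C)C(C)(C)C)c2ccc(OCc3ccccc3)c(OC)c2)ccc1OCc1ccccc1 | intermediate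
13 | (2S,3S)-2,3-bis[(S)-(4-benzyloxy-3-methoxyphenyl)(tert-butyldimethylsilyloxy)methyl]butanedial (not isolated) | COc1cc([C@@H](O[Si](C)(C)C(C)(C)C)[C@@H](C=O)[C@H](C=O)[C@H](O[Si](C)(C)C(C)(C)C)c2ccc(OCc3ccccc3)c(OC)c2)ccc1OCc1ccccc1 | intermediate
14 | (2R,3R)-2,3-bis[(S)-(4-benzyloxy-3-methoxyphenyl)(tert-butyldimethylsilyloxy)methyl]butane-1,4-diol | COc1cc([C@@H](O[Si](C)(C)C(C)(C)C)[C@@H](CO)[C@H](CO)[C@H](O[Si](C)(C)C(C)(C)C)c2ccc(OCc3ccccc3)c(OC)c2)ccc1OCc1ccccc1 | intermediate
15 | (3R,4R)-3,4-bis[(S)-(4-benzyloxy-3-methoxyphenyl)(tert-butyldimethylsilyloxy)methyl]tetrahydrofuran | COc1cc([C@@H](O[Si](C)(C)C(C)(C)C)[C@H]2COC[C@@H]2[C@H](O[Si](C)(C)C(C)(C)C)c2ccc(OCc3ccccc3)c(OC)c2)ccc1OCc1ccccc1 | intermediate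
16 | (3R,4R)-3,4-bis[(S)-(4-benzyloxy-3-methoxyphenyl)(hydroxy)methyl]tetrahydrofuran | COc1cc([C@@H](O)[C@H]2COC[C@@H]2[C@H](O)c2ccc(OCc3ccccc3)c(OC)c2)ccc1OCc1ccccc1 | intermediate
17 | (3R,4R)-3,4-bis[(S)-hydroxy(4-hydroxy-3-methoxyphenyl)methyl]tetrahydrofuran | COc1cc([C@@H](O)[C@H]2COC[C@@H]2[C@H](O)c2ccc(O)c(OC)c2)ccc1O | target

Total step count: 11. Longest linear sequence: 11 steps (from 1 and 2 to 17).

Steps most likely to fail

Step 5. What may go wrong: the second, more hindered cinnamate unit reacts sluggishly, the cross-conjugated enolate is protonated at the γ-carbon, or face discrimination at the α-branched alkene is poor. Fallback (benzylic stereocentres by ketone reduction instead of C–B formation): setting out from 1, SnCl2-catalysed homologation with methyl diazoacetate (Roskamp reaction, CH2Cl2, rt) should give methyl 3-(4-benzyloxy-3-methoxyphenyl)-3-oxopropanoate F1. Oxidative coupling of its sodium enolate (NaH, then I2, THF, 0 °C) should give dimethyl 2,3-bis(4-benzyloxy-3-methoxybenzoyl)succinate F2, whose α-carbons epimerise freely. Twofold asymmetric transfer hydrogenation of the aryl ketones with RuCl(p-cymene)[(S,S)-TsDPEN] and HCO2H/Et3N at rt should then deliver the (S,S)-diol diester 9, which comes back to the route in the lactonisation half of step 6.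

Step 6. What may go wrong: base-mediated epimerisation at C8/C8' is outrun by β-elimination of the lactone carboxylate (loss of a C7 stereocentre as a benzylidene), or the mixture stalls at lactones that cannot close the second ring. Fallback (kinetic selection with recycling instead of equilibration): setting out from 9, lactonisation without strong base (toluene, 4 Å MS, cat. 2-hydroxypyridine, 80 °C) should give 10 only from the diastereomer that is 7,8-syn at both ends, and 10 is crystallised. The remaining hydroxy lactones, chiefly the all-trans methyl (2S,3S,4R)-2-(4-benzyloxy-3-methoxyphenyl)-4-[(S)-(4-benzyloxy-3-methoxyphenyl)(hydroxy)methyl]-5-oxotetrahydrofuran-3-carboxylate F3, are acetylated (Ac2O, Et3N, DMAP, CH2Cl2) to the acetate F4. DBU in toluene at 80 °C should then remove the acetate and open the lactone by two β-eliminations. After acidification this returns acid 5, which goes through steps 4 and 5 again.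

Step 7. What may go wrong: incomplete twofold aminolysis of the hindered bis-lactone, Lewis-acid-assisted ionisation of the electron-rich benzylic lactone C–O bond, or relactonisation of the hydroxy amide before silylation. Fallback (tell the oxygens apart after full reduction instead of during ring opening): setting out from 10, LiAlH4 (THF, 0 °C) should give (2R,3R)-2,3-bis[(S)-(4-benzyloxy-3-methoxyphenyl)(hydroxy)methyl]butane-1,4-diol F5. Persilylation (TBSOTf, 2,6-lutidine, CH2Cl2) should give the tetrakis(tert-butyldimethylsilyl) ether F6. Selective cleavage of the two primary silyl ethers (HF·pyridine, pyridine/THF, 0 °C) should then give diol 14, where the route is rejoined before step 9.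

Further compounds

F1 | step 5 | methyl 3-(4-benzyloxy-3-methoxyphenyl)-3-oxopropanoate | COC(=O)CC(=O)c1ccc(OCc2ccccc2)c(OC)c1
F2 | step 5 | dimethyl 2,3-bis(4-benzyloxy-3-methoxybenzoyl)succinate | COC(=O)C(C(=O)c1ccc(OCc2ccccc2)c(OC)c1)C(C(=O)c1ccc(OCc2ccccc2)c(OC)c1)C(=O)OC
F3 | step 6 | methyl (2S,3S,4R)-2-(4-benzyloxy-3-methoxyphenyl)-4-[(S)-(4-benzyloxy-3-methoxyphenyl)(hydroxy)methyl]-5-oxotetrahydrofuran-3-carboxylate | COc1cc([C@H]2OC(=O)[C@@H]([C@H](O)c3ccc(OCc4ccccc4)c(OC)c3)[C@@H]2C(=O)OC)ccc1OCc1ccccc1
F4 | step 6 | methyl (2S,3S,4R)-4-[(S)-acetoxy(4-benzyloxy-3-methoxyphenyl)methyl]-2-(4-benzyloxy-3-methoxyphenyl)-5-oxotetrahydrofuran-3-carboxylate | COc1cc([C@H]2OC(=O)[C@@H]([C@H](OC(C)=O)c3ccc(OCc4ccccc4)c(OC)c3)[C@@H]2C(=O)OC)ccc1OCc1ccccc1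
F5 | step 7 | (2R,3R)-2,3-bis[(S)-(4-benzyloxy-3-methoxyphenyl)(hydroxy)methyl]butane-1,4-diol | COc1cc([C@@H](O)[C@@H](CO)[C@H](CO)[C@H](O)c2ccc(OCc3ccccc3)c(OC)c2)ccc1OCc1ccccc1
F6 | step 7 | (2R,3R)-1,4-bis(tert-butyldimethylsilyloxy)-2,3-bis[(S)-(4-benzyloxy-3-methoxyphenyl)(tert-butyldimethylsilyloxy)methyl]butane | COc1cc([C@@H](O[Si](C)(C)C(C)(C)C)[C@@H](CO[Si](C)(C)C(C)(C)C)[C@H](CO[Si](C)(C)C(C)(C)C)[C@H](O[Si](C)(C)C(C)(C)C)c2ccc(OCc3ccccc3)c(OC)c2)ccc1OCc1ccccc1
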